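**Strategy**

The dihydrofuran ring (O1–C2–C3–C3a–C7a) is made by enlarging an oxetane. Its benzo ring carries its only substituent at C5, para to O1, which is the oxygen pattern of p-benzoquinone. A Paternò–Büchi addition of the quinone C=O to a protected piceatannol-type stilbene gives a trans-2,3-diaryl spiro-oxetane on a cyclohexadienone, which is resolved. In the key step acid triggers a dienone–phenol rearrangement: C3 shifts from the spiro carbon to the neighbouring ring carbon, so the oxetane expands to the dihydrobenzofuran while the six-membered ring aromatises. Both stereocentres are carried over, and the former quinone carbonyl ends as the C5 phenol, the handle (triflate, Heck) for the stilbene arm.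

Key step: step 4

Assumption: 3′-hydroxypterostilbene (1) is taken as a commercially available stilbenoid; compound 5 is a racemate and its SMILES shows the enantiomer that step 3 isolates.

**Route**

Step 1
Reactants: 1 3′-hydroxypterostilbene [(E)-4-[2-(3,5-dimethoxyphenyl)ethenyl]benzene-1,2-diol]; 2 methanesulfonyl chloride
Product: 3 (E)-4-[2-(3,5-dimethoxyphenyl)ethenyl]-1,2-phenylene dimethanesulfonate
Conditions: MsCl (2.5 equiv), Et3N (3 equiv), CH2Cl2, 0 °C to rt
Reagents that add atoms: methanesulfonyl chloride, CS(=O)(=O)Cl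
Why: O-Sulfonylation (mesylation) of both catechol hydroxyls; the mesylates make this ring the electron-poor aryl group that directs the regiochemistry of step 2 and keeps the benzylic C–O bond from ionising in step 4, and they are inert to light, acid and Pd(0).

Step 2
Reactants: 3 stilbene bis-mesylate; 4 p-benzoquinone
Product: 5 racemic trans spiro-oxetane, rac-4-[(2S,3R)-3-(3,5-dimethoxyphenyl)-7-oxo-1-oxaspiro[3.5]nona-5,8-dien-2-yl]-1,2-phenylene dimethanesulfonate
Conditions: 4 (2 equiv), benzene, Ar, hν (λ > 410 nm), 20 °C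
Reagents that add atoms: p-benzoquinone, O=C1C=CC(=O)C=C1
Why: Paternò–Büchi [2+2] photocycloaddition of triplet (n,π*) benzoquinone to a stilbene, a known entry to 2,3-diaryl spiro-oxetanes; the stepwise C–O then C–C bond formation lets the open intermediate relax, so the trans relationship of C2 and C3 should result from either alkene isomer (racemic), and the quinone oxygen should bond to the alkene carbon beside the electron-poor bis(mesyloxy)phenyl ring because the radical or cationic character left on the other carbon is better tolerated beside the 3,5-dimethoxyphenyl ring.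

Step 3
Reactants: 5 racemic trans spiro-oxetane
Product: 6 4-[(2S,3R)-3-(3,5-dimethoxyphenyl)-7-oxo-1-oxaspiro[3.5]nona-5,8-dien-2-yl]-1,2-phenylene dimethanesulfonate (single enantiomer)
Conditions: preparative SFC on immobilised amylose tris(3,5-dimethylphenylcarbamate), CO2/i-PrOH, no additive
Reagents that add atoms: none
Why: Resolution of enantiomers by chromatography on a chiral stationary phase, which fixes the absolute configuration that steps 4–8 carry into the target; the neutral oxetane should survive additive-free elution, and the (2S,3R) assignment is to be confirmed by anomalous-dispersion X-ray analysis (sulfur atoms).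

Step 4
Reactants: 6 (2S,3R)-spiro-oxetane
Product: 8 4-[(2S,3S)-3-(3,5-dimethoxyphenyl)-5-hydroxy-2,3-dihydro-1-benzofuran-2-yl]-1,2-phenylene dimethanesulfonate, via ring-expanded oxocarbenium ion 7 (not isolated)
Conditions: TfOH (10 mol %), CH2Cl2, −40 to 0 °C
Reagents that add atoms: none
Why: Acid-catalysed dienone–phenol rearrangement of a quinone–alkene spiro-oxetane, a known route to 2,3-dihydrobenzofuran-5-ols: O-protonation of the cross-conjugated dienone places positive charge on C5/C9 next to the spiro carbon C4, and the benzylic carbon C3 shifts from C4 to C5 to give oxocarbenium ion 7, which loses the C5 proton and aromatises. The five-membered ring is therefore not closed by a cyclisation but formed by a suprafacial 1,2-carbon shift (Wagner–Meerwein type) that enlarges the oxetane (O1, C2, C3, C4) by the ring carbon C5, driven by release of oxetane strain and by aromatisation. C3 migrates with retention and the C2–O1 bond is never broken, so the trans (2S,3R)-oxetane should give the trans (2S,3S)-dihydrobenzofuran without loss of enantiopurity (the change of descriptor at C3 is only a CIP effect). The step needs carbon and not oxygen migration, which is secured because only the carbon shift leaves the charge on C4 as an oxygen-stabilised oxocarbenium ion; this puts the hydroxyl para to O1, at C5, where the target carries its side chain. It also needs the oxetane C2–O1 bond not to ionise, which the electron-poor 3,4-bis(mesyloxy)phenyl group on C2 secures.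

Step 5
Reactants: 8 (2S,3S)-dihydrobenzofuran-5-ol; 9 trifluoromethanesulfonic anhydride
Product: 10 (2S,3S)-2-[3,4-bis(methanesulfonyloxy)phenyl]-3-(3,5-dimethoxyphenyl)-2,3-dihydro-1-benzofuran-5-yl trifluoromethanesulfonate
Conditions: Tf2O (1.2 equiv), pyridine, CH2Cl2, 0 °C
Reagents that add atoms: trifluoromethanesulfonic anhydride, O=S(=O)(OS(=O)(=O)C(F)(F)F)C(F)(F)F
Why: O-Triflation of the phenol turns the former quinone oxygen into the only Pd-reactive leaving group of the molecule, the aryl mesylates being inert under the coupling conditions of step 6.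

Step 6
Reactants: 10 aryl triflate; 11 3,5-dimethoxystyrene
Product: 12 4-{(2S,3S)-3-(3,5-dimethoxyphenyl)-5-[(E)-2-(3,5-dimethoxyphenyl)ethenyl]-2,3-dihydro-1-benzofuran-2-yl}-1,2-phenylene dimethanesulfonate
Conditions: PdCl2(PPh3)2 (5 mol %), LiCl (3 equiv), Et3N (3 equiv), DMF, 100 °C
Reagents that add atoms: 3,5-dimethoxystyrene, C=Cc1cc(OC)cc(OC)c1
Why: Mizoroki–Heck coupling of the aryl triflate under chloride-modified (neutral-pathway) conditions should arylate the terminal alkene carbon and give the E-stilbene by syn-insertion and syn-β-hydride elimination; neither stereocentre is involved.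

Step 7
Reactants: 12 bis-mesylate
Product: 13 4-{(2S,3S)-3-(3,5-dimethoxyphenyl)-5-[(E)-2-(3,5-dimethoxyphenyl)ethenyl]-2,3-dihydro-1-benzofuran-2-yl}benzene-1,2-diol
Conditions: LDA (5 equiv), THF, −78 to 0 °C; degassed aq NH4Cl
Reagents that add atoms: none
Why: Known base-induced cleavage of aryl methanesulfonates: LDA deprotonates the S–CH3 group and sulfene is expelled (E1cB) at low temperature, which should free the catechol without touching the methyl ethers, the alkene or the two benzylic stereocentres, whose C–H bonds are far less acidic than the mesyl protons.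

Step 8
Reactants: 13 catechol tetramethyl ether
Product: 14 5-[(E)-2-[(2S,3S)-2-(3,4-dihydroxyphenyl)-3-(3,5-dihydroxyphenyl)-2,3-dihydro-1-benzofuran-5-yl]ethenyl]benzene-1,3-diol (CNP0207985.1)
Conditions: BBr3 (12 equiv), CH2Cl2, Ar, −78 °C to rt; MeOH, then H2O
Reagents that add atoms: none
Why: Lewis-acid O-demethylation of aryl methyl ethers with BBr3, as used for methylated stilbenoids, should free the four remaining phenols; the catechol is held as its borate during the reaction, which tempers its donor effect on the benzylic C2–O1 bond, and the stereocentres are not touched.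

**Compound list**

1 | 3′-hydroxypterostilbene, (E)-4-[2-(3,5-dimethoxyphenyl)ethenyl]benzene-1,2-diol | COc1cc(/C=C/c2ccc(O)c(O)c2)cc(OC)c1 | starting material
2 | methanesulfonyl chloride | CS(=O)(=O)Cl | starting material
3 | (E)-4-[2-(3,5-dimethoxyphenyl)ethenyl]-1,2-phenylene dimethanesulfonate | COc1cc(/C=C/c2ccc(OS(C)(=O)=O)c(OS(C)(=O)=O)c2)cc(OC)c1 | intermediate
4 | p-benzoquinone | O=C1C=CC(=O)C=C1 | starting material
5 | rac-4-[(2S,3R)-3-(3,5-dimethoxyphenyl)-7-oxo-1-oxaspiro[3.5]nona-5,8-dien-2-yl]-1,2-phenylene dimethanesulfonate (racemate, 2,3-trans) | O=C1C=CC2(C=C1)[C@H](c1cc(OC)cc(OC)c1)[C@@H](c1ccc(OS(C)(=O)=O)c(OS(C)(=O)=O)c1)O2 | intermediate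
6 | 4-[(2S,3R)-3-(3,5-dimethoxyphenyl)-7-oxo-1-oxaspiro[3.5]nona-5,8-dien-2-yl]-1,2-phenylene dimethanesulfonate (single enantiomer) | O=C1C=CC2(C=C1)[C@H](c1cc(OC)cc(OC)c1)[C@@H](c1ccc(OS(C)(=O)=O)c(OS(C)(=O)=O)c1)O2 | intermediate
7 | ring-expanded oxocarbenium ion: C3a-protonated form of 8, 2-[3,4-bis(mesyloxy)phenyl]-3-(3,5-dimethoxyphenyl)-5-hydroxy-3,3a-dihydro-2H-1-benzofuran-1-ium (C2 and C3 as in 8; C3a not defined, lost on deprotonation) | OC1=CC2[C@H](c3cc(OC)cc(OC)c3)[C@@H](c3ccc(OS(C)(=O)=O)c(OS(C)(=O)=O)c3)[O+]=C2C=C1 | intermediate (not isolated)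
8 | 4-[(2S,3S)-3-(3,5-dimethoxyphenyl)-5-hydroxy-2,3-dihydro-1-benzofuran-2-yl]-1,2-phenylene dimethanesulfonate | Oc1ccc2c(c1)[C@H](c1cc(OC)cc(OC)c1)[C@@H](c1ccc(OS(C)(=O)=O)c(OS(C)(=O)=O)c1)O2 | intermediate
9 | trifluoromethanesulfonic anhydride | O=S(=O)(OS(=O)(=O)C(F)(F)F)C(F)(F)F | starting material
10 | (2S,3S)-2-[3,4-bis(methanesulfonyloxy)phenyl]-3-(3,5-dimethoxyphenyl)-2,3-dihydro-1-benzofuran-5-yl trifluoromethanesulfonate | O=S(=O)(Oc1ccc2c(c1)[C@H](c1cc(OC)cc(OC)c1)[C@@H](c1ccc(OS(C)(=O)=O)c(OS(C)(=O)=O)c1)O2)C(F)(F)F | intermediate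
11 | 3,5-dimethoxystyrene | C=Cc1cc(OC)cc(OC)c1 | starting material
12 | 4-{(2S,3S)-3-(3,5-dimethoxyphenyl)-5-[(E)-2-(3,5-dimethoxyphenyl)ethenyl]-2,3-dihydro-1-benzofuran-2-yl}-1,2-phenylene dimethanesulfonate | COc1cc(OC)cc(/C=C/c2ccc3c(c2)[C@H](c2cc(OC)cc(OC)c2)[C@@H](c2ccc(OS(C)(=O)=O)c(OS(C)(=O)=O)c2)O3)c1 | intermediate
13 | 4-{(2S,3S)-3-(3,5-dimethoxyphenyl)-5-[(E)-2-(3,5-dimethoxyphenyl)ethenyl]-2,3-dihydro-1-benzofuran-2-yl}benzene-1,2-diol | COc1cc(OC)cc(/C=C/c2ccc3c(c2)[C@H](c2cc(OC)cc(OC)c2)[C@@H](c2ccc(O)c(O)c2)O3)c1 | intermediate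
14 | 5-[(E)-2-[(2S,3S)-2-(3,4-dihydroxyphenyl)-3-(3,5-dihydroxyphenyl)-2,3-dihydro-1-benzofuran-5-yl]ethenyl]benzene-1,3-diol | Oc1cc(O)cc(/C=C/c2ccc3c(c2)[C@H](c2cc(O)cc(O)c2)[C@@H](c2ccc(O)c(O)c2)O3)c1 | target

**Step count**

Total step count: 8. Longest linear sequence: 8 steps (1 to 14).

**Steps most likely to fail**

1. Step 2 (Paternò–Büchi addition). What may go wrong: the first C–O bond may form at the wrong alkene carbon, so that the regioisomeric oxetane dominates, or triplet energy transfer to the stilbene and hydrogen abstraction by the quinone may outrun cycloaddition. Fallback, from 3 back to 8: it replaces steps 2–4 by polar chemistry, needs no resolution, and gives up the oxetane. Shi epoxidation of 3 with the enantiomeric ketone catalyst and Oxone should give the (2S,3S)-trans-epoxide F1. Friedel–Crafts opening with excess hydroquinone in hexafluoroisopropanol, at the benzylic carbon beside the dimethoxyphenyl ring (the only one that can carry positive charge) and with inversion, should give the hydroquinone adduct F2. Mitsunobu cyclisation (PPh3, DIAD, THF) of the ortho phenol onto the secondary alcohol, with inversion at C2, then gives 8.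

2. Step 4 (key step). What may go wrong: under the acid needed to protonate the weakly basic dienone, the oxetane C2–O1 bond may ionise (cycloreversion, loss of configuration at C2), or oxygen may migrate instead of carbon. Fallback, from 6 back to 12: the ring expansion is kept but runs through a cation that forms under much milder acid, and steps 5 and 6 are no longer needed. Takai olefination of 3,5-dimethoxybenzaldehyde gives (E)-1-(2-iodoethenyl)-3,5-dimethoxybenzene F3. Its alkenylmagnesium derivative (i-PrMgCl·LiCl) is added to the dienone carbonyl of 6 (LaCl3·2LiCl, THF, −40 °C) to give the tertiary dienol F4 as a mixture of C7 epimers. A trace of PPTS in CH2Cl2 should ionise the doubly allylic alcohol, and the same 1,2-shift of C3 followed by proton loss (dienol–benzene rearrangement) gives 12.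

3. Step 8 (demethylation). What may go wrong: Lewis-acid-assisted heterolysis of the benzylic C2–O1 bond once the catechol is free (ring opening, epimerisation at C2), and acid-induced oligomerisation of the stilbene. Fallback, from 10 back to 14: the methyl ethers are removed early, where the C2 aryl ring is still deactivated and no alkene is present, and the phenols are carried as silyl ethers. BBr3 on 10 should give the resorcinol F5, and TBSCl/imidazole its bis(silyl ether) F6. 3,5-Dihydroxybenzaldehyde is silylated to the aldehyde F7 and methylenated (Ph3P=CH2) to the styrene F8. Heck coupling of F6 with F8 under the conditions of step 6 gives the silylated stilbene F9, LDA as in step 7 gives the catechol F10, and Et3N·3HF in THF then gives 14.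

**Further compounds**

F1 | step 2 | 4-[(2S,3S)-3-(3,5-dimethoxyphenyl)oxiran-2-yl]-1,2-phenylene dimethanesulfonate | O1[C@@H](c2cc(OC)cc(OC)c2)[C@@H]1c1ccc(OS(C)(=O)=O)c(OS(C)(=O)=O)c1
F2 | step 2 | 4-[(1R,2S)-2-(2,5-dihydroxyphenyl)-2-(3,5-dimethoxyphenyl)-1-hydroxyethyl]-1,2-phenylene dimethanesulfonate | Oc1ccc(O)c(c1)[C@H](c1cc(OC)cc(OC)c1)[C@H](c1ccc(OS(C)(=O)=O)c(OS(C)(=O)=O)c1)O
F3 | step 4 | (E)-1-(2-iodoethenyl)-3,5-dimethoxybenzene | COc1cc(/C=C/I)cc(OC)c1
F4 | step 4 | 4-[(2S,3R)-3-(3,5-dimethoxyphenyl)-7-[(E)-2-(3,5-dimethoxyphenyl)ethenyl]-7-hydroxy-1-oxaspiro[3.5]nona-5,8-dien-2-yl]-1,2-phenylene dimethanesulfonate (C7 epimers) | COc1cc(OC)cc(/C=C/C2(O)C=CC3(C=C2)[C@H](c2cc(OC)cc(OC)c2)[C@@H](c2ccc(OS(C)(=O)=O)c(OS(C)(=O)=O)c2)O3)c1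
F5 | step 8 | (2S,3S)-2-[3,4-bis(methanesulfonyloxy)phenyl]-3-(3,5-dihydroxyphenyl)-2,3-dihydro-1-benzofuran-5-yl trifluoromethanesulfonate | O=S(=O)(Oc1ccc2c(c1)[C@H](c1cc(O)cc(O)c1)[C@@H](c1ccc(OS(C)(=O)=O)c(OS(C)(=O)=O)c1)O2)C(F)(F)F
F6 | step 8 | (2S,3S)-2-[3,4-bis(methanesulfonyloxy)phenyl]-3-[3,5-bis(tert-butyldimethylsilyloxy)phenyl]-2,3-dihydro-1-benzofuran-5-yl trifluoromethanesulfonate | O=S(=O)(Oc1ccc2c(c1)[C@H](c1cc(O[Si](C)(C)C(C)(C)C)cc(O[Si](C)(C)C(C)(C)C)c1)[C@@H](c1ccc(OS(C)(=O)=O)c(OS(C)(=O)=O)c1)O2)C(F)(F)F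
F7 | step 8 | 3,5-bis(tert-butyldimethylsilyloxy)benzaldehyde | O=Cc1cc(O[Si](C)(C)C(C)(C)C)cc(O[Si](C)(C)C(C)(C)C)c1
F8 | step 8 | 3,5-bis(tert-butyldimethylsilyloxy)styrene | C=Cc1cc(O[Si](C)(C)C(C)(C)C)cc(O[Si](C)(C)C(C)(C)C)c1
F9 | step 8 | 4-{(2S,3S)-3-[3,5-bis(tert-butyldimethylsilyloxy)phenyl]-5-[(E)-2-[3,5-bis(tert-butyldimethylsilyloxy)phenyl]ethenyl]-2,3-dihydro-1-benzofuran-2-yl}-1,2-phenylene dimethanesulfonate | CC(C)(C)[Si](C)(C)Oc1cc(O[Si](C)(C)C(C)(C)C)cc(/C=C/c2ccc3c(c2)[C@H](c2cc(O[Si](C)(C)C(C)(C)C)cc(O[Si](C)(C)C(C)(C)C)c2)[C@@H](c2ccc(OS(C)(=O)=O)c(OS(C)(=O)=O)c2)O3)c1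
F10 | step 8 | 4-{(2S,3S)-3-[3,5-bis(tert-butyldimethylsilyloxy)phenyl]-5-[(E)-2-[3,5-bis(tert-butyldimethylsilyloxy)phenyl]ethenyl]-2,3-dihydro-1-benzofuran-2-yl}benzene-1,2-diol | CC(C)(C)[Si](C)(C)Oc1cc(O[Si](C)(C)C(C)(C)C)cc(/C=C/c2ccc3c(c2)[C@H](c2cc(O[Si](C)(C)C(C)(C)C)cc(O[Si](C)(C)C(C)(C)C)c2)[C@@H](c2ccc(O)c(O)c2)O3)c1
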